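**Retrosynthetic overview**

1. Locants: C1 quaternary C–CH3, C2 CH–OH, C3 CH2, C4 C(OH)(i-Pr), C5 ring-fusion CH, C6 CH–O-aroyl, C7=C8(CH3), C9 C=O, C10 CH2. β is the face of the C1 methyl group, α the opposite face.
2. The plan rests on the seven-membered ring C5–C6–C7–C8–C9–C10–C1, in which the C6 oxygen and the C9 carbonyl are 1,4-related through C7=C8. The target is therefore the C6-reduced, acylated form of a cyclohept-7-ene-6,9-dione, and C8–C9 is cut as acyl carbon (C9) plus enone β-carbon (C8).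
3. Ring order: the cyclopentane comes first, from (R)-4-hydroxycyclopent-2-enone (anti cuprate addition sets C5, enolate alkylation sets C1, C4–OH-directed reduction sets C2, isopropyl addition to the C4 ketone sets C4). The seven-membered ring is closed last, by 7-endo cyclisation of the C9 acyl radical from a phenyl selenoester onto the C5 crotonyl ketone.
4. Endgame: C7–C8 dehydrogenation of the 6,9-dione, C4–OH-directed reduction of C6, esterification with silyl-protected 4-hydroxybenzoic acid, global desilylation.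

Key step: step 16

Remark: C8 is left unassigned in 20, 21 and 26 (epimer mixtures are carried on), because C8 becomes sp2 in steps 13 and 17.

**Route**

Step 1
Reactants: 1 (R)-4-hydroxycyclopent-2-en-1-one
Product: 2 (R)-4-(triethylsilyloxy)cyclopent-2-en-1-one
Conditions: Et3SiCl, imidazole, CH2Cl2, 0 °C
Reagents that add atoms: chlorotriethylsilane, CC[Si](CC)(CC)Cl
Why: Routine silylation of the secondary alcohol under mild base should leave the C4 stereocentre and the enone untouched.

Step 2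
Reactants: 2 (R)-4-(triethylsilyloxy)cyclopent-2-en-1-one
Product: 3 (R)-2-iodo-4-(triethylsilyloxy)cyclopent-2-en-1-one
Conditions: I2, pyridine/CH2Cl2, 0 °C → rt
Reagents that add atoms: iodine, [I][I]
Why: Pyridine-mediated α-iodination of an enone (conjugate addition of pyridine, iodination of the enolate, elimination) is specific for the α-carbon, the future C1.

Step 3
Reactants: 3 (R)-2-iodo-4-(triethylsilyloxy)cyclopent-2-en-1-one
Product: 4 (R)-2-methyl-4-(triethylsilyloxy)cyclopent-2-en-1-one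
Conditions: MeZnCl, Pd2(dba)3 (cat.), P(2-furyl)3, THF/DMF, rt
Reagents that add atoms: methylzinc chloride, C[Zn]Cl
Why: Negishi cross-coupling of the α-iodoenone installs the C1 methyl group under neutral conditions that should not eliminate the γ-silyloxy group.

Step 4
Reactants: 4 (R)-2-methyl-4-(triethylsilyloxy)cyclopent-2-en-1-one
Product: 5 (3R,4R)-2-methyl-3-(prop-1-en-2-yl)-4-(triethylsilyloxy)-1-(trimethylsilyloxy)cyclopent-1-ene
Conditions: CH2=C(CH3)MgBr, CuBr·SMe2 (10 mol%), Me3SiCl, HMPA, THF, −78 °C; Et3N, pentane work-up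
Reagents that add atoms: isopropenylmagnesium bromide, CC(=C)[Mg]Br; chlorotrimethylsilane, C[Si](C)(C)Cl
Why: Copper-catalysed, chlorosilane-accelerated conjugate addition of the Grignard reagent should occur anti to the C4 silyloxy group, which sets C5, and trap the enolate regiospecifically as the silyl enol ether.

Step 5
Reactants: 5 (3R,4R)-2-methyl-3-(prop-1-en-2-yl)-4-(triethylsilyloxy)-1-(trimethylsilyloxy)cyclopent-1-ene; 6 tert-butyl bromoacetate
Product: 9 tert-butyl 2-[4α-hydroxy-1β-methyl-2-oxo-5β-(prop-1-en-2-yl)cyclopentyl]acetate, via lithium enolate 7 (not isolated), via C4-triethylsilyl ketone 8 (not isolated)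
Conditions: MeLi, THF, 0 °C; DMPU, then 6, −78 → −30 °C; then 1 M HCl, THF, 0 °C
Reagents that add atoms: tert-butyl bromoacetate (6), CC(C)(C)OC(=O)CBr
Why: Methyllithium cleaves the O–Si bond to the regiodefined tetrasubstituted lithium enolate, whose alkylation by the reactive α-bromo ester should occur anti to the adjacent C5 isopropenyl group (C1 quaternary centre, CH2CO2t-Bu α), and the cold acidic quench removes the secondary silyl ether before the β-silyloxy ketone can eliminate.

Step 6
Reactants: 9 tert-butyl 2-[4α-hydroxy-1β-methyl-2-oxo-5β-(prop-1-en-2-yl)cyclopentyl]acetate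
Product: 10 tert-butyl 2-[2β,4α-dihydroxy-1β-methyl-5β-(prop-1-en-2-yl)cyclopentyl]acetate
Conditions: Me4NBH(OAc)3, MeCN/AcOH (1:1), −30 °C
Reagents that add atoms: none
Why: In this Saksena–Evans hydroxyl-directed reduction the C4 α-hydroxyl binds boron and delivers hydride to the α-face of the C2 ketone, which should give the trans-1,3-diol with the C2 hydroxyl β, cis to the C1 methyl group.

Step 7
Reactants: 10 tert-butyl 2-[2β,4α-dihydroxy-1β-methyl-5β-(prop-1-en-2-yl)cyclopentyl]acetate
Product: 12 tert-butyl 2-[2β-(tert-butyldimethylsilyloxy)-1β-methyl-5β-(prop-1-en-2-yl)-4α-(triethylsilyloxy)cyclopentyl]acetate, via C4-triethylsilyl ether 11 (not isolated)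
Conditions: Et3SiCl (1.05 equiv), imidazole, CH2Cl2, −40 °C; then t-BuMe2SiOTf, 2,6-lutidine, −40 → 0 °C
Reagents that add atoms: chlorotriethylsilane, CC[Si](CC)(CC)Cl; tert-butyldimethylsilyl triflate, CC(C)(C)[Si](C)(C)OS(=O)(=O)C(F)(F)F
Why: Sequential silylation should differentiate the diol, because the silyl chloride reacts first at the less hindered C4 hydroxyl and the neopentyl C2 hydroxyl is then capped with the more reactive silyl triflate.

Step 8
Reactants: 12 tert-butyl 2-[2β-(tert-butyldimethylsilyloxy)-1β-methyl-5β-(prop-1-en-2-yl)-4α-(triethylsilyloxy)cyclopentyl]acetate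
Product: 13 tert-butyl 2-[2β-(tert-butyldimethylsilyloxy)-4α-hydroxy-1β-methyl-5β-(prop-1-en-2-yl)cyclopentyl]acetate
Conditions: PPTS, MeOH/CH2Cl2, 0 °C → rt
Reagents that add atoms: none
Why: Mild acid methanolysis should cleave the secondary triethylsilyl ether while the hindered tert-butyldimethylsilyl ether and the tert-butyl ester persist.

Step 9
Reactants: 13 tert-butyl 2-[2β-(tert-butyldimethylsilyloxy)-4α-hydroxy-1β-methyl-5β-(prop-1-en-2-yl)cyclopentyl]acetate
Product: 14 tert-butyl 2-[2β-(tert-butyldimethylsilyloxy)-1β-methyl-4-oxo-5β-(prop-1-en-2-yl)cyclopentyl]acetate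
Conditions: Dess–Martin periodinane, NaHCO3, CH2Cl2, 0 °C
Reagents that add atoms: none
Why: Buffered Dess–Martin oxidation should give the C4 ketone without moving the β,γ-double bond into conjugation or epimerising C5, and the ketone is used at once.

Step 10
Reactants: 14 tert-butyl 2-[2β-(tert-butyldimethylsilyloxy)-1β-methyl-4-oxo-5β-(prop-1-en-2-yl)cyclopentyl]acetate
Product: 15 tert-butyl 2-[2β-(tert-butyldimethylsilyloxy)-4β-hydroxy-4α-isopropyl-1β-methyl-5β-(prop-1-en-2-yl)cyclopentyl]acetate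
Conditions: i-PrMgCl, LaCl3·2LiCl, THF, −20 → 0 °C
Reagents that add atoms: isopropylmagnesium chloride, CC(C)[Mg]Cl
Why: Lanthanide-promoted Grignard 1,2-addition suppresses enolisation and β-hydride reduction, and attack anti to the adjacent C5 isopropenyl group (the β-face also carries the C2 silyloxy group) should set C4 with isopropyl α and hydroxyl β.

Step 11
Reactants: 15 tert-butyl 2-[2β-(tert-butyldimethylsilyloxy)-4β-hydroxy-4α-isopropyl-1β-methyl-5β-(prop-1-en-2-yl)cyclopentyl]acetate
Product: 16 tert-butyl 2-[2β-(tert-butyldimethylsilyloxy)-4α-isopropyl-1β-methyl-5β-(prop-1-en-2-yl)-4β-(triethylsilyloxy)cyclopentyl]acetate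
Conditions: Et3SiOTf, 2,6-lutidine, CH2Cl2, −78 → 0 °C
Reagents that add atoms: triethylsilyl triflate, CC[Si](CC)(CC)OS(=O)(=O)C(F)(F)F
Why: Silyl triflate silylation caps the hindered tertiary alcohol, so that it cannot add to the enone or be lost by retro-aldol cleavage in later steps.

Step 12
Reactants: 16 tert-butyl 2-[2β-(tert-butyldimethylsilyloxy)-4α-isopropyl-1β-methyl-5β-(prop-1-en-2-yl)-4β-(triethylsilyloxy)cyclopentyl]acetate
Product: 17 tert-butyl 2-[5β-acetyl-2β-(tert-butyldimethylsilyloxy)-4α-isopropyl-1β-methyl-4β-(triethylsilyloxy)cyclopentyl]acetate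
Conditions: O3, CH2Cl2/MeOH, −78 °C; Me2S, −78 °C → rt
Reagents that add atoms: ozone, [O-][O+]=O
Why: Ozonolysis of the only alkene with reductive work-up gives the C6 methyl ketone, and the C5 configuration (acetyl trans to isopropyl and to the acetate arm) is also the thermodynamically preferred one.

Step 13
Reactants: 17 tert-butyl 2-[5β-acetyl-2β-(tert-butyldimethylsilyloxy)-4α-isopropyl-1β-methyl-4β-(triethylsilyloxy)cyclopentyl]acetate; 18 acetaldehyde
Product: 22 tert-butyl 2-[5β-((E)-but-2-enoyl)-2β-(tert-butyldimethylsilyloxy)-4α-isopropyl-1β-methyl-4β-(triethylsilyloxy)cyclopentyl]acetate, via lithium enolate 19 (not isolated), via aldol 20 (not isolated), via mesylate 21 (not isolated)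
Conditions: LDA, THF, −78 °C; CH3CHO; AcOH; crude: MsCl, Et3N, CH2Cl2, 0 °C; DBU, rt
Reagents that add atoms: acetaldehyde (18), CC=O
Why: Aldol condensation: kinetic deprotonation occurs at the unhindered methyl group and not at the buried C5–H, and mesylation of the aldol followed by E1cB elimination through C7 should give the (E)-enone.

Step 14
Reactants: 22 tert-butyl 2-[5β-((E)-but-2-enoyl)-2β-(tert-butyldimethylsilyloxy)-4α-isopropyl-1β-methyl-4β-(triethylsilyloxy)cyclopentyl]acetate
Product: 24 2-[5β-((E)-but-2-enoyl)-2β-(tert-butyldimethylsilyloxy)-4α-isopropyl-1β-methyl-4β-(triethylsilyloxy)cyclopentyl]acetic acid, via trimethylsilyl ester 23 (not isolated)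
Conditions: Me3SiOTf, 2,6-lutidine, CH2Cl2, 0 °C; pH 5 buffer work-up
Reagents that add atoms: none
Why: Silyl triflate-mediated cleavage of the tert-butyl ester (loss of 2-methylpropene) gives the silyl ester, which hydrolyses on work-up, and the buffered conditions should spare both silyl ethers, which protic acid would not.

Step 15
Reactants: 24 2-[5β-((E)-but-2-enoyl)-2β-(tert-butyldimethylsilyloxy)-4α-isopropyl-1β-methyl-4β-(triethylsilyloxy)cyclopentyl]acetic acid
Product: 25 Se-phenyl 2-[5β-((E)-but-2-enoyl)-2β-(tert-butyldimethylsilyloxy)-4α-isopropyl-1β-methyl-4β-(triethylsilyloxy)cyclopentyl]ethaneselenoate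
Conditions: N-(phenylselanyl)phthalimide, Bu3P, CH2Cl2, −20 °C → rt
Reagents that add atoms: N-(phenylselanyl)phthalimide, O=C1N([Se]c2ccccc2)C(=O)c2ccccc12
Why: Grieco-type selenoesterification through the acyloxyphosphonium ion consumes the selenolate as it forms, so conjugate addition to the β-methylated enone should not compete, and neither silyloxy group can lactonise.

Step 16
Reactants: 25 Se-phenyl 2-[5β-((E)-but-2-enoyl)-2β-(tert-butyldimethylsilyloxy)-4α-isopropyl-1β-methyl-4β-(triethylsilyloxy)cyclopentyl]ethaneselenoate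
Product: 26 trans-fused (5α-H) 2β-(tert-butyldimethylsilyloxy)-4α-isopropyl-1β,8-dimethyl-4β-(triethylsilyloxy)hydroazulene-6,9-dione (C8 epimers)
Conditions: Bu3SnH (1.3 equiv), AIBN (0.2 equiv), syringe pump over 6 h, benzene, 80 °C, 0.004 M
Reagents that add atoms: none
Why: The tributyltin radical abstracts the phenylselanyl group to give the C9 acyl radical, which adds to the β-carbon C8 of the C5 crotonyl ketone, and the resulting C7 α-keto radical is quenched by the stannane, which carries the chain. The closest known reaction type is the tin-hydride-mediated cyclisation of acyl radicals from phenyl selenoesters onto α,β-unsaturated carbonyl acceptors, for which seven-membered endo closures are documented. The ring C5–C6–C7–C8–C9–C10–C1 closes in the 7-endo-trig mode and is trans-fused because C1 and C5 are fixed beforehand and take no part in the bond formation. The only new stereocentre, C8, is formed without control and is left unassigned, since step 17 makes it sp2. The step needs endo rather than 6-exo closure and cyclisation rather than hydrogen transfer or decarbonylation: the nucleophilic acyl radical is polarity-matched with the electrophilic C8 and gives a stabilised radical whereas attack at C7 is mismatched, slow stannane addition at high dilution holds back hydrogen transfer, and a primary acyl radical loses CO only slowly at 80 °C.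

Step 17
Reactants: 26 trans-fused (5α-H) 2β-(tert-butyldimethylsilyloxy)-4α-isopropyl-1β,8-dimethyl-4β-(triethylsilyloxy)hydroazulene-6,9-dione (C8 epimers)
Product: 27 trans-fused 2β-(tert-butyldimethylsilyloxy)-4α-isopropyl-1β,8-dimethyl-4β-(triethylsilyloxy)hydroazul-7-ene-6,9-dione
Conditions: IBX (2.5 equiv), DMSO/fluorobenzene, 70 °C
Reagents that add atoms: none
Why: IBX dehydrogenation of a ketone through its enol can only desaturate C7–C8, because the other α-carbons (C5 and C10) adjoin the hydrogen-free C4 and C1, and it should give the doubly conjugated ene-dione from either C8 epimer.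

Step 18
Reactants: 27 trans-fused 2β-(tert-butyldimethylsilyloxy)-4α-isopropyl-1β,8-dimethyl-4β-(triethylsilyloxy)hydroazul-7-ene-6,9-dione
Product: 28 trans-fused 2β-(tert-butyldimethylsilyloxy)-4β-hydroxy-4α-isopropyl-1β,8-dimethylhydroazul-7-ene-6,9-dione
Conditions: HF·pyridine, pyridine, THF, 0 °C
Reagents that add atoms: none
Why: Buffered fluoride desilylation should remove the triethylsilyl ether faster than the hindered tert-butyldimethylsilyl ether at C2, and the free β-hydroxy ene-dione is taken on at once.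

Step 19
Reactants: 28 trans-fused 2β-(tert-butyldimethylsilyloxy)-4β-hydroxy-4α-isopropyl-1β,8-dimethylhydroazul-7-ene-6,9-dione
Product: 29 trans-fused 2β-(tert-butyldimethylsilyloxy)-4β,6α-dihydroxy-4α-isopropyl-1β,8-dimethylhydroazul-7-en-9-one
Conditions: Me4NBH(OAc)3, MeCN/AcOH (1:1), −30 °C
Reagents that add atoms: none
Why: In this Saksena–Evans reduction the reagent attacks only a ketone that carries a β-hydroxyl, so C9 is left alone, and boron bound to the C4 β-hydroxyl can reach only the β-face of C6, which should give the 1,3-anti diol with the C6 hydroxyl α.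

Step 20
Reactants: 30 4-hydroxybenzoic acid
Product: 32 4-(tert-butyldimethylsilyloxy)benzoic acid, via bis-silylated acid 31 (not isolated)
Conditions: t-BuMe2SiCl (2.3 equiv), imidazole, DMF, rt; then AcOH/H2O/THF (3:1:1), rt
Reagents that add atoms: tert-butyldimethylsilyl chloride, CC(C)(C)[Si](C)(C)Cl
Why: Exhaustive silylation followed by selective hydrolysis of the labile silyl ester leaves the aryl silyl ether in place.

Step 21
Reactants: 29 trans-fused 2β-(tert-butyldimethylsilyloxy)-4β,6α-dihydroxy-4α-isopropyl-1β,8-dimethylhydroazul-7-en-9-one; 32 4-(tert-butyldimethylsilyloxy)benzoic acid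
Product: 33 C6 α-[4-(tert-butyldimethylsilyloxy)benzoate] of 29
Conditions: EDC·HCl, DMAP, CH2Cl2, rt
Reagents that add atoms: 4-(tert-butyldimethylsilyloxy)benzoic acid (32), CC(C)(C)[Si](C)(C)Oc1ccc(C(=O)O)cc1
Why: Steglich esterification should acylate the secondary allylic C6 hydroxyl, while the tertiary C4 hydroxyl is inert and C2 is still silylated.

Step 22
Reactants: 33 C6 α-[4-(tert-butyldimethylsilyloxy)benzoate] of 29
Product: 34 CNP0199397.1
Conditions: HF·pyridine, THF, 0 °C → rt
Reagents that add atoms: none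
Why: Fluoride-mediated cleavage of the aryl and the C2 silyl ethers under mildly acidic conditions should leave the allylic ester, the enone and the tertiary alcohol unchanged.

**Compound list**

1 | (R)-4-hydroxycyclopent-2-en-1-one | O=C1C=C[C@H](O)C1 | starting material
2 | (R)-4-(triethylsilyloxy)cyclopent-2-en-1-one | O=C1C=C[C@H](O[Si](CC)(CC)CC)C1 | intermediate
3 | (R)-2-iodo-4-(triethylsilyloxy)cyclopent-2-en-1-one | O=C1C(I)=C[C@H](O[Si](CC)(CC)CC)C1 | intermediate
4 | (R)-2-methyl-4-(triethylsilyloxy)cyclopent-2-en-1-one | O=C1C(C)=C[C@H](O[Si](CC)(CC)CC)C1 | intermediate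
5 | (3R,4R)-2-methyl-3-(prop-1-en-2-yl)-4-(triethylsilyloxy)-1-(trimethylsilyloxy)cyclopent-1-ene | CC(=C)[C@@H]1C(C)=C(O[Si](C)(C)C)C[C@H]1O[Si](CC)(CC)CC | intermediate
6 | tert-butyl bromoacetate | CC(C)(C)OC(=O)CBr | starting material
7 | lithium enolate from 5 (C2–OLi, C1=C2; not isolated) | CC(=C)[C@@H]1C(C)=C(O[Li])C[C@H]1O[Si](CC)(CC)CC | intermediate
8 | tert-butyl 2-[1β-methyl-2-oxo-5β-(prop-1-en-2-yl)-4α-(triethylsilyloxy)cyclopentyl]acetate (not isolated) | CC(=C)[C@@H]1[C@@](C)(CC(=O)OC(C)(C)C)C(=O)C[C@H]1O[Si](CC)(CC)CC | intermediate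
9 | tert-butyl 2-[4α-hydroxy-1β-methyl-2-oxo-5β-(prop-1-en-2-yl)cyclopentyl]acetate | CC(=C)[C@@H]1[C@@](C)(CC(=O)OC(C)(C)C)C(=O)C[C@H]1O | intermediate
10 | tert-butyl 2-[2β,4α-dihydroxy-1β-methyl-5β-(prop-1-en-2-yl)cyclopentyl]acetate | CC(=C)[C@@H]1[C@@](C)(CC(=O)OC(C)(C)C)[C@H](O)C[C@H]1O | intermediate
11 | tert-butyl 2-[2β-hydroxy-1β-methyl-5β-(prop-1-en-2-yl)-4α-(triethylsilyloxy)cyclopentyl]acetate (not isolated) | CC(=C)[C@@H]1[C@@](C)(CC(=O)OC(C)(C)C)[C@H](O)C[C@H]1O[Si](CC)(CC)CC | intermediate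
12 | tert-butyl 2-[2β-(tert-butyldimethylsilyloxy)-1β-methyl-5β-(prop-1-en-2-yl)-4α-(triethylsilyloxy)cyclopentyl]acetate | CC(=C)[C@@H]1[C@@](C)(CC(=O)OC(C)(C)C)[C@H](O[Si](C)(C)C(C)(C)C)C[C@H]1O[Si](CC)(CC)CC | intermediate
13 | tert-butyl 2-[2β-(tert-butyldimethylsilyloxy)-4α-hydroxy-1β-methyl-5β-(prop-1-en-2-yl)cyclopentyl]acetate | CC(=C)[C@@H]1[C@@](C)(CC(=O)OC(C)(C)C)[C@H](O[Si](C)(C)C(C)(C)C)C[C@H]1O | intermediate
14 | tert-butyl 2-[2β-(tert-butyldimethylsilyloxy)-1β-methyl-4-oxo-5β-(prop-1-en-2-yl)cyclopentyl]acetate | CC(=C)[C@@H]1[C@@](C)(CC(=O)OC(C)(C)C)[C@H](O[Si](C)(C)C(C)(C)C)CC1=O | intermediate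
15 | tert-butyl 2-[2β-(tert-butyldimethylsilyloxy)-4β-hydroxy-4α-isopropyl-1β-methyl-5β-(prop-1-en-2-yl)cyclopentyl]acetate | CC(=C)[C@@H]1[C@@](C)(CC(=O)OC(C)(C)C)[C@H](O[Si](C)(C)C(C)(C)C)C[C@@]1(O)C(C)C | intermediate
16 | tert-butyl 2-[2β-(tert-butyldimethylsilyloxy)-4α-isopropyl-1β-methyl-5β-(prop-1-en-2-yl)-4β-(triethylsilyloxy)cyclopentyl]acetate | CC(=C)[C@@H]1[C@@](C)(CC(=O)OC(C)(C)C)[C@H](O[Si](C)(C)C(C)(C)C)C[C@@]1(O[Si](CC)(CC)CC)C(C)C | intermediate
17 | tert-butyl 2-[5β-acetyl-2β-(tert-butyldimethylsilyloxy)-4α-isopropyl-1β-methyl-4β-(triethylsilyloxy)cyclopentyl]acetate | CC(=O)[C@@H]1[C@@](C)(CC(=O)OC(C)(C)C)[C@H](O[Si](C)(C)C(C)(C)C)C[C@@]1(O[Si](CC)(CC)CC)C(C)C | intermediate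
18 | acetaldehyde | CC=O | starting material
19 | lithium enolate of 17 at the acetyl methyl group (not isolated) | C=C(O[Li])[C@@H]1[C@@](C)(CC(=O)OC(C)(C)C)[C@H](O[Si](C)(C)C(C)(C)C)C[C@@]1(O[Si](CC)(CC)CC)C(C)C | intermediate
20 | aldol: 5β-(3-hydroxybutanoyl) analogue of 17 (C8 epimers; not isolated) | CC(O)CC(=O)[C@@H]1[C@@](C)(CC(=O)OC(C)(C)C)[C@H](O[Si](C)(C)C(C)(C)C)C[C@@]1(O[Si](CC)(CC)CC)C(C)C | intermediate
21 | mesylate: 5β-[3-(methanesulfonyloxy)butanoyl] analogue of 17 (C8 epimers; not isolated) | CC(OS(C)(=O)=O)CC(=O)[C@@H]1[C@@](C)(CC(=O)OC(C)(C)C)[C@H](O[Si](C)(C)C(C)(C)C)C[C@@]1(O[Si](CC)(CC)CC)C(C)C | intermediate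
22 | tert-butyl 2-[5β-((E)-but-2-enoyl)-2β-(tert-butyldimethylsilyloxy)-4α-isopropyl-1β-methyl-4β-(triethylsilyloxy)cyclopentyl]acetate | C/C=C/C(=O)[C@@H]1[C@@](C)(CC(=O)OC(C)(C)C)[C@H](O[Si](C)(C)C(C)(C)C)C[C@@]1(O[Si](CC)(CC)CC)C(C)C | intermediate
23 | trimethylsilyl ester corresponding to 22 (not isolated) | C/C=C/C(=O)[C@@H]1[C@@](C)(CC(=O)O[Si](C)(C)C)[C@H](O[Si](C)(C)C(C)(C)C)C[C@@]1(O[Si](CC)(CC)CC)C(C)C | intermediate
24 | 2-[5β-((E)-but-2-enoyl)-2β-(tert-butyldimethylsilyloxy)-4α-isopropyl-1β-methyl-4β-(triethylsilyloxy)cyclopentyl]acetic acid | C/C=C/C(=O)[C@@H]1[C@@](C)(CC(=O)O)[C@H](O[Si](C)(C)C(C)(C)C)C[C@@]1(O[Si](CC)(CC)CC)C(C)C | intermediate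
25 | Se-phenyl selenoester of 24 (radical precursor) | C/C=C/C(=O)[C@@H]1[C@@](C)(CC(=O)[Se]c2ccccc2)[C@H](O[Si](C)(C)C(C)(C)C)C[C@@]1(O[Si](CC)(CC)CC)C(C)C | intermediate
26 | trans-fused (5α-H) 2β-(tert-butyldimethylsilyloxy)-4α-isopropyl-1β,8-dimethyl-4β-(triethylsilyloxy)hydroazulene-6,9-dione (C8 epimers) | CC1CC(=O)[C@@H]2[C@@](C)(CC1=O)[C@H](O[Si](C)(C)C(C)(C)C)C[C@@]2(O[Si](CC)(CC)CC)C(C)C | intermediate
27 | trans-fused 2β-(tert-butyldimethylsilyloxy)-4α-isopropyl-1β,8-dimethyl-4β-(triethylsilyloxy)hydroazul-7-ene-6,9-dione | CC1=CC(=O)[C@@H]2[C@@](C)(CC1=O)[C@H](O[Si](C)(C)C(C)(C)C)C[C@@]2(O[Si](CC)(CC)CC)C(C)C | intermediate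
28 | trans-fused 2β-(tert-butyldimethylsilyloxy)-4β-hydroxy-4α-isopropyl-1β,8-dimethylhydroazul-7-ene-6,9-dione | CC1=CC(=O)[C@@H]2[C@@](C)(CC1=O)[C@H](O[Si](C)(C)C(C)(C)C)C[C@@]2(O)C(C)C | intermediate
29 | trans-fused 2β-(tert-butyldimethylsilyloxy)-4β,6α-dihydroxy-4α-isopropyl-1β,8-dimethylhydroazul-7-en-9-one | CC1=C[C@H](O)[C@@H]2[C@@](C)(CC1=O)[C@H](O[Si](C)(C)C(C)(C)C)C[C@@]2(O)C(C)C | intermediate
30 | 4-hydroxybenzoic acid | OC(=O)c1ccc(O)cc1 | starting material
31 | tert-butyldimethylsilyl 4-(tert-butyldimethylsilyloxy)benzoate (not isolated) | CC(C)(C)[Si](C)(C)OC(=O)c1ccc(O[Si](C)(C)C(C)(C)C)cc1 | intermediate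
32 | 4-(tert-butyldimethylsilyloxy)benzoic acid | CC(C)(C)[Si](C)(C)Oc1ccc(C(=O)O)cc1 | intermediate
33 | C6 α-[4-(tert-butyldimethylsilyloxy)benzoate] of 29 | CC1=C[C@H](OC(=O)c3ccc(O[Si](C)(C)C(C)(C)C)cc3)[C@@H]2[C@@](C)(CC1=O)[C@H](O[Si](C)(C)C(C)(C)C)C[C@@]2(O)C(C)C | intermediate
34 | CNP0199397.1 (2β,4β-dihydroxy-6α-(4-hydroxybenzoyloxy)-4α-isopropyl-1β,8-dimethyl-trans-hydroazul-7-en-9-one) | CC1=C[C@H](OC(=O)c2ccc(O)cc2)[C@@H]2[C@@](C)(CC1=O)[C@H](O)C[C@@]2(O)C(C)C | target

**Step count and risks**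

Total step count: 22. Longest linear sequence: 21 steps (steps 1–19, 21 and 22; step 20 makes the acid side chain).

The three steps most likely to fail:

Step 16. Hydrogen transfer to the acyl radical, loss of CO or 6-exo closure may outrun the slow attack on the methyl-bearing C8. The fallback makes the same C8–C9 bond by a polar acyl-anion addition. It sets out from 25, which is reduced on purpose under chain conditions at high stannane concentration (Bu3SnH in excess, Et3B/air, toluene, −20 °C) to the C9 aldehyde F1. The aldehyde F1 is then cyclised by an intramolecular Stetter reaction (3-benzyl-5-(2-hydroxyethyl)-4-methylthiazolium chloride, Et3N, 1,4-dioxane, 70 °C), in which the carbene-derived acyl anion equivalent adds to C8 of the crotonyl ketone. The fallback comes back to the route at 26.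

Step 17. Desaturation may stall or run unselectively at 70 °C, and the tertiary silyl ether may be lost with subsequent β-elimination. The fallback separates enolisation from oxidation (Saegusa–Ito sequence). It sets out from 26, which is converted with Me3SiOTf and Et3N (CH2Cl2, 0 °C) into the bis(trimethylsilyl) dienol ether F2. The dienol ether F2 is oxidised with Pd(OAc)2 in MeCN at rt, and the fallback comes back at 27.

Step 19. Boron–oxygen exchange at the hindered tertiary alcohol may be slow, so that intermolecular hydride attack at C9 or at C7=C8 of the electron-poor ene-dione, or conjugate addition of the free C4 hydroxyl, intervenes. The fallback changes the order so that the directed reduction is run on a saturated ketone. It sets out from 26, which is desilylated at C4 (HF·pyridine, pyridine, THF, 0 °C) to the hydroxy dione F3. Directed reduction of F3 (Me4NBH(OAc)3, MeCN/AcOH, −30 °C) gives the saturated C6 α-alcohol F4, and esterification with 32 (EDC·HCl, DMAP, CH2Cl2) gives the saturated C6 ester F5. IBX (DMSO/fluorobenzene, 70 °C) then desaturates the C9 ketone, which has a β-hydrogen only on the C8–C7 side, and the fallback comes back at 33.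

**Further compounds**

F1 | step 16 | 2-[5β-((E)-but-2-enoyl)-2β-(tert-butyldimethylsilyloxy)-4α-isopropyl-1β-methyl-4β-(triethylsilyloxy)cyclopentyl]acetaldehyde | C/C=C/C(=O)[C@@H]1[C@@](C)(CC=O)[C@H](O[Si](C)(C)C(C)(C)C)C[C@@]1(O[Si](CC)(CC)CC)C(C)C
F2 | step 17 | 6,9-bis(trimethylsilyloxy)hydroazula-6,8-diene derived from 26 | CC=1C=C(O[Si](C)(C)C)[C@@H]2[C@@](C)(CC=1O[Si](C)(C)C)[C@H](O[Si](C)(C)C(C)(C)C)C[C@@]2(O[Si](CC)(CC)CC)C(C)C
F3 | step 19 | trans-fused 2β-(tert-butyldimethylsilyloxy)-4β-hydroxy-4α-isopropyl-1β,8-dimethylhydroazulene-6,9-dione (C8 epimers) | CC1CC(=O)[C@@H]2[C@@](C)(CC1=O)[C@H](O[Si](C)(C)C(C)(C)C)C[C@@]2(O)C(C)C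
F4 | step 19 | trans-fused 2β-(tert-butyldimethylsilyloxy)-4β,6α-dihydroxy-4α-isopropyl-1β,8-dimethylhydroazulen-9-one (C8 epimers) | CC1C[C@H](O)[C@@H]2[C@@](C)(CC1=O)[C@H](O[Si](C)(C)C(C)(C)C)C[C@@]2(O)C(C)C
F5 | step 19 | C6 α-[4-(tert-butyldimethylsilyloxy)benzoate] of F4 (C8 epimers) | CC1C[C@H](OC(=O)c3ccc(O[Si](C)(C)C(C)(C)C)cc3)[C@@H]2[C@@](C)(CC1=O)[C@H](O[Si](C)(C)C(C)(C)C)C[C@@]2(O)C(C)C
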